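**Retrosynthetic overview**
- The target comes from its 5-O-MOM ether by acetal cleavage; nothing after the key step changes oxidation level or configuration.
- The MOM-protected flavanone is cut at C2–C1' into a 5,7-dioxygenated chromone and a 2-geranyl-3,4-dimethoxyphenylboronic acid; one rhodium-catalysed asymmetric 1,4-addition makes this bond and the only stereocenter (C2, S). The enabling feature is ring C held at the chromone oxidation level: O1–C2=C3–C4=O is a flat vinylogous ester with an electrophilic, prochiral C2, while C1' of ring B can carry boron beside the geranyl-bearing C2'.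
- The boronic acid comes from 4-bromoveratrole and geranyl bromide: the bromine at C1' first directs lithiation to C2' (flanked by Br and the 3'-OMe) for geranylation and is then exchanged for boron.
- The chromone comes from 2',6'-dihydroxy-4'-methoxyacetophenone and DMF-DMA (which supplies C2). Rings A and B are bought; ring C is the only ring formed, closed in step 3 as the pyranone before the coupling.

Key step: step 5

Remark: the stereodescriptor in the given SMILES corresponds to 2S and the C2=C3 alkene of the geranyl chain is E; the three starting materials 1, 2 and 9 are taken as commercial.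

**Step 1**
Reactants: 1 4-bromo-1,2-dimethoxybenzene; 2 geranyl bromide [(2E)-1-bromo-3,7-dimethylocta-2,6-diene]
Product: 5 1-bromo-2-[(2E)-3,7-dimethylocta-2,6-dien-1-yl]-3,4-dimethoxybenzene, via aryllithium 3 (not isolated), via arylcopper 4 (not isolated)
Conditions: LiN(iPr)2 (LDA, 1.1 equiv), THF, −78 °C; CuBr·SMe2 (1.1 equiv), −78 °C; then 2, −78 → −20 °C
Reagents that add atoms: none
Why: Directed ortho-lithiation by the amide base should remove the most acidic ring proton, the one flanked by Br and the neighbouring methoxy group, without bromine–lithium exchange, and after transmetalation the arylcopper should be allylated at the primary carbon of geranyl bromide (allylic substitution of an organocopper), which leaves the 2E alkene untouched.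

**Step 2**
Reactants: 5 1-bromo-2-[(2E)-3,7-dimethylocta-2,6-dien-1-yl]-3,4-dimethoxybenzene
Product: 8 {2-[(2E)-3,7-dimethylocta-2,6-dien-1-yl]-3,4-dimethoxyphenyl}boronic acid, via aryllithium 6 (not isolated), via lithium aryltriisopropoxyborate 7 (not isolated)
Conditions: n-BuLi, THF, −78 °C; B(OiPr)3, −78 °C → rt; 1 M aq. HCl, 0 °C
Reagents that add atoms: triisopropyl borate CC(C)OB(OC(C)C)OC(C)C; water O
Why: Bromine–lithium exchange at −78 °C should be much faster than deprotonation of the benzylic–allylic CH2 or any reaction of the alkenes, and trapping of the aryllithium with the borate followed by hydrolysis is the standard lithiation–borylation route to arylboronic acids.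

**Step 3**
Reactants: 9 1-(2,6-dihydroxy-4-methoxyphenyl)ethan-1-one
Product: 11 5-hydroxy-7-methoxy-4H-chromen-4-one, via enaminone 10 (not isolated)
Conditions: Me2NCH(OMe)2 (DMF-DMA, 1.5 equiv), toluene, 90 °C; then 2 M aq. HCl, CH2Cl2, rt
Reagents that add atoms: N,N-dimethylformamide dimethyl acetal COC(OC)N(C)C
Why: Enaminone route to chromones: condensation of the acetyl CH3 with the amide acetal, then acid-promoted intramolecular oxa-Michael addition of one of the two equivalent phenols and loss of dimethylamine should close ring C, the other phenol remaining as the hydrogen-bonded 5-OH.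

**Step 4**
Reactants: 11 5-hydroxy-7-methoxy-4H-chromen-4-one
Product: 12 7-methoxy-5-(methoxymethoxy)-4H-chromen-4-one
Conditions: NaH, DMF, 0 °C; MOMCl, 0 °C → rt
Reagents that add atoms: chloromethyl methyl ether COCCl
Why: Williamson ether synthesis on the sodium phenoxide should mask the acidic 5-OH, which together with the C4 carbonyl could otherwise bind rhodium as a chelating ketophenolate and lower the electrophilicity of C2 in step 5.

**Step 5**
Reactants: 12 7-methoxy-5-(methoxymethoxy)-4H-chromen-4-one; 8 {2-[(2E)-3,7-dimethylocta-2,6-dien-1-yl]-3,4-dimethoxyphenyl}boronic acid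
Product: 13 (2S)-2-{2-[(2E)-3,7-dimethylocta-2,6-dien-1-yl]-3,4-dimethoxyphenyl}-7-methoxy-5-(methoxymethoxy)-2,3-dihydro-4H-chromen-4-one
Conditions: [RhCl(C2H4)2]2 (2.5 mol %), (S)-MeO-F12-BIPHEP [(S)-2,2'-bis{bis(3,4,5-trifluorophenyl)phosphino}-6,6'-dimethoxy-1,1'-biphenyl] (5.5 mol %), aq. KOH (20 mol %), 8 (2.5 equiv, in two portions), toluene/H2O 10:1, 50 °C
Reagents that add atoms: none
Why: Hayashi–Miyaura reaction (rhodium-catalysed asymmetric 1,4-addition of an arylboronic acid to an enone), a reaction type with close precedent on 5,7-dioxygenated chromones. The hydroxorhodium–bisphosphine complex formed from the chloride dimer and KOH takes the aryl group from 8 by transmetalation, the aryl–rhodium bond adds across C2=C3 of 12 with the aryl group going to C2, and water protonates the resulting oxa-π-allyl rhodium enolate at C3 and returns the hydroxorhodium species. No ring is closed; the step joins ring B to the preformed ring C and brings ring C to the chromanone level. The new stereocenter C2 is controlled by the (S)-biaryl bisphosphine alone: it should leave open the face of the flat chromone from which O1, C3 and H at C2 run clockwise (Re face), the face selection that (S)-BINAP-type rhodium catalysts show on 2-cyclohexenone, and aryl delivery there gives 2S. The step needs 1,4-addition to outrun protodeboronation of the ortho-substituted, electron-rich boronic acid and needs the product to escape retro-oxa-Michael ring opening; the MOM ether (no acidic or chelating 5-OH), the electron-poor ligand, the substoichiometric base, the moderate temperature and the portionwise excess of 8 are meant to secure this. The trisubstituted alkenes of the geranyl chain are too hindered to insert into the aryl–rhodium bond or to displace the bisphosphine.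

**Step 6**
Reactants: 13 (2S)-2-{2-[(2E)-3,7-dimethylocta-2,6-dien-1-yl]-3,4-dimethoxyphenyl}-7-methoxy-5-(methoxymethoxy)-2,3-dihydro-4H-chromen-4-one
Product: 14 (2S)-2-{2-[(2E)-3,7-dimethylocta-2,6-dien-1-yl]-3,4-dimethoxyphenyl}-5-hydroxy-7-methoxy-2,3-dihydro-4H-chromen-4-one
Conditions: HCl (1.25 M in MeOH), MeOH/THF, 0 °C → rt
Reagents that add atoms: none
Why: Acid-catalysed acetal cleavage (transacetalisation to methanol) should free the hydrogen-bonded 5-OH under conditions that do not enolise C3, so that no retro-oxa-Michael opening can touch the 2S center, and that are mild enough to leave the trisubstituted alkenes unprotonated.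

**Compound list**
1 | 4-bromo-1,2-dimethoxybenzene (4-bromoveratrole) | COc1ccc(Br)cc1OC | starting material
2 | geranyl bromide, (2E)-1-bromo-3,7-dimethylocta-2,6-diene | BrC/C=C(\C)CCC=C(C)C | starting material
3 | (6-bromo-2,3-dimethoxyphenyl)lithium | COc1ccc(Br)c([Li])c1OC | intermediate
4 | (6-bromo-2,3-dimethoxyphenyl)copper | COc1ccc(Br)c([Cu])c1OC | intermediate
5 | 1-bromo-2-[(2E)-3,7-dimethylocta-2,6-dien-1-yl]-3,4-dimethoxybenzene | COc1ccc(Br)c(C/C=C(\C)CCC=C(C)C)c1OC | intermediate
6 | {2-[(2E)-3,7-dimethylocta-2,6-dien-1-yl]-3,4-dimethoxyphenyl}lithium | COc1ccc([Li])c(C/C=C(\C)CCC=C(C)C)c1OC | intermediate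
7 | lithium {2-[(2E)-3,7-dimethylocta-2,6-dien-1-yl]-3,4-dimethoxyphenyl}triisopropoxyborate | [Li+].CC(C)O[B-](OC(C)C)(OC(C)C)c1ccc(OC)c(OC)c1C/C=C(\C)CCC=C(C)C | intermediate
8 | {2-[(2E)-3,7-dimethylocta-2,6-dien-1-yl]-3,4-dimethoxyphenyl}boronic acid | OB(O)c1ccc(OC)c(OC)c1C/C=C(\C)CCC=C(C)C | intermediate
9 | 1-(2,6-dihydroxy-4-methoxyphenyl)ethan-1-one | CC(=O)c1c(O)cc(OC)cc1O | starting material
10 | (2E)-1-(2,6-dihydroxy-4-methoxyphenyl)-3-(dimethylamino)prop-2-en-1-one | CN(C)/C=C/C(=O)c1c(O)cc(OC)cc1O | intermediate
11 | 5-hydroxy-7-methoxy-4H-chromen-4-one | COc1cc(O)c2c(=O)ccoc2c1 | intermediate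
12 | 7-methoxy-5-(methoxymethoxy)-4H-chromen-4-one | COCOc1cc(OC)cc2occc(=O)c12 | intermediate
13 | (2S)-2-{2-[(2E)-3,7-dimethylocta-2,6-dien-1-yl]-3,4-dimethoxyphenyl}-7-methoxy-5-(methoxymethoxy)-2,3-dihydro-4H-chromen-4-one | COc1cc(OCOC)c2c(c1)O[C@H](c1ccc(OC)c(OC)c1C/C=C(\C)CCC=C(C)C)CC2=O | intermediate
14 | (2S)-2-{2-[(2E)-3,7-dimethylocta-2,6-dien-1-yl]-3,4-dimethoxyphenyl}-5-hydroxy-7-methoxy-2,3-dihydro-4H-chromen-4-one | COc1cc(O)c2c(c1)O[C@H](c1ccc(OC)c(OC)c1C/C=C(\C)CCC=C(C)C)CC2=O | target

**Total step count:** 6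
**Longest linear sequence:** 4 steps (1 → 2 → 5 → 6, or 3 → 4 → 5 → 6)

**Steps most likely to fail**

1. Step 5 (key step). What may go wrong: the ortho-geranyl group slows transmetalation and insertion, so that protodeboronation of the electron-rich boronic acid consumes 8 first. Facial discrimination may also be incomplete, and base-mediated retro-oxa-Michael opening of the product may erode the configuration. The sense of induction is assigned by analogy and should be checked with phenylboronic acid, whose product is the MOM ether of pinostrobin, a flavanone of known configuration.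
Fallback (stoichiometric organocopper conjugate addition followed by resolution, in place of asymmetric catalysis): it sets out from bromide 5 and chromone 12 and comes back to the route at 13. Bromide 5 is converted with n-BuLi (THF, −78 °C) into aryllithium 6, and CuI (0.5 equiv) turns this into lithium bis{2-[(2E)-3,7-dimethylocta-2,6-dien-1-yl]-3,4-dimethoxyphenyl}cuprate F1. Addition of 12 together with TMSCl at −78 °C should give the silyl enol ether, racemic 2-{2-[(2E)-3,7-dimethylocta-2,6-dien-1-yl]-3,4-dimethoxyphenyl}-7-methoxy-5-(methoxymethoxy)-4-[(trimethylsilyl)oxy]-2H-chromene F2. Aqueous work-up should hydrolyse it to the racemic MOM-protected flavanone F3. Preparative HPLC on a chiral stationary phase then separates the enantiomers, and the 2S enantiomer is 13.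

2. Step 1. What may go wrong: loss of LiBr from the ortho-bromoaryllithium 3 (aryne formation) before transmetalation, deprotonation at another ring position or bromine migration, and attack of the arylcopper at the tertiary allylic terminus.
Fallback (an oxygen substituent at C1' as second directing group and later leaving group, so that no ortho-halo organometallic is needed): it sets out from geranyl bromide 2 and comes back to the route at 13. Purchased 3,4-dimethoxyphenol F4 is protected (MOMCl, iPr2NEt, CH2Cl2) as 1,2-dimethoxy-4-(methoxymethoxy)benzene F5. n-BuLi (THF, 0 °C) should lithiate the position between the MOM ether and the neighbouring methoxy group to give [2,3-dimethoxy-6-(methoxymethoxy)phenyl]lithium F6. CuBr·SMe2 converts this into [2,3-dimethoxy-6-(methoxymethoxy)phenyl]copper F7, and 2 allylates it to 2-[(2E)-3,7-dimethylocta-2,6-dien-1-yl]-3,4-dimethoxy-1-(methoxymethoxy)benzene F8. Mild acid (HCl in MeOH, rt) frees 2-[(2E)-3,7-dimethylocta-2,6-dien-1-yl]-3,4-dimethoxyphenol F9, and Tf2O/pyridine gives 2-[(2E)-3,7-dimethylocta-2,6-dien-1-yl]-3,4-dimethoxyphenyl trifluoromethanesulfonate F10. Miyaura borylation (B2pin2, PdCl2(dppf), KOAc, dioxane, 80 °C) gives the pinacol boronate 2-{2-[(2E)-3,7-dimethylocta-2,6-dien-1-yl]-3,4-dimethoxyphenyl}-4,4,5,5-tetramethyl-1,3,2-dioxaborolane F11. This takes the place of 8 under the conditions of step 5 and should deliver 13.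

3. Step 6. What may go wrong: protonation of the trisubstituted alkenes during acidic MOM cleavage (hydrochlorination, hydration or cation–olefin cyclisation of the geranyl chain), or incomplete cleavage.
Fallback (a fluoride-labile silyl ether in place of the acid-labile acetal): it sets out from chromone 11 and comes back to the route at 14. Chromone 11 is silylated (TIPSOTf, 2,6-lutidine, CH2Cl2) to 7-methoxy-5-[(triisopropylsilyl)oxy]-4H-chromen-4-one F12. The conditions of step 5 with 8 should give (2S)-2-{2-[(2E)-3,7-dimethylocta-2,6-dien-1-yl]-3,4-dimethoxyphenyl}-7-methoxy-5-[(triisopropylsilyl)oxy]-2,3-dihydro-4H-chromen-4-one F13. Bu4NF buffered with AcOH (THF, 0 °C) then removes the silyl group to give 14.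

**Further compounds**
F1 | step 5 | lithium bis{2-[(2E)-3,7-dimethylocta-2,6-dien-1-yl]-3,4-dimethoxyphenyl}cuprate | [Li+].COc1ccc([Cu-]c2ccc(OC)c(OC)c2C/C=C(\C)CCC=C(C)C)c(C/C=C(\C)CCC=C(C)C)c1OC
F2 | step 5 | racemic 2-{2-[(2E)-3,7-dimethylocta-2,6-dien-1-yl]-3,4-dimethoxyphenyl}-7-methoxy-5-(methoxymethoxy)-4-[(trimethylsilyl)oxy]-2H-chromene | COCOc1cc(OC)cc2OC(c3ccc(OC)c(OC)c3C/C=C(\C)CCC=C(C)C)C=C(O[Si](C)(C)C)c12
F3 | step 5 | racemic 2-{2-[(2E)-3,7-dimethylocta-2,6-dien-1-yl]-3,4-dimethoxyphenyl}-7-methoxy-5-(methoxymethoxy)-2,3-dihydro-4H-chromen-4-one | COc1cc(OCOC)c2c(c1)OC(c1ccc(OC)c(OC)c1C/C=C(\C)CCC=C(C)C)CC2=O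
F4 | step 1 | 3,4-dimethoxyphenol (purchased) | COc1ccc(O)cc1OC
F5 | step 1 | 1,2-dimethoxy-4-(methoxymethoxy)benzene | COCOc1ccc(OC)c(OC)c1
F6 | step 1 | [2,3-dimethoxy-6-(methoxymethoxy)phenyl]lithium | COCOc1ccc(OC)c(OC)c1[Li]
F7 | step 1 | [2,3-dimethoxy-6-(methoxymethoxy)phenyl]copper | COCOc1ccc(OC)c(OC)c1[Cu]
F8 | step 1 | 2-[(2E)-3,7-dimethylocta-2,6-dien-1-yl]-3,4-dimethoxy-1-(methoxymethoxy)benzene | COCOc1ccc(OC)c(OC)c1C/C=C(\C)CCC=C(C)C
F9 | step 1 | 2-[(2E)-3,7-dimethylocta-2,6-dien-1-yl]-3,4-dimethoxyphenol | Oc1ccc(OC)c(OC)c1C/C=C(\C)CCC=C(C)C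
F10 | step 1 | 2-[(2E)-3,7-dimethylocta-2,6-dien-1-yl]-3,4-dimethoxyphenyl trifluoromethanesulfonate | O=S(=O)(Oc1ccc(OC)c(OC)c1C/C=C(\C)CCC=C(C)C)C(F)(F)F
F11 | step 1 | 2-{2-[(2E)-3,7-dimethylocta-2,6-dien-1-yl]-3,4-dimethoxyphenyl}-4,4,5,5-tetramethyl-1,3,2-dioxaborolane | CC1(C)OB(OC1(C)C)c1ccc(OC)c(OC)c1C/C=C(\C)CCC=C(C)C
F12 | step 6 | 7-methoxy-5-[(triisopropylsilyl)oxy]-4H-chromen-4-one | COc1cc(O[Si](C(C)C)(C(C)C)C(C)C)c2c(=O)ccoc2c1
F13 | step 6 | (2S)-2-{2-[(2E)-3,7-dimethylocta-2,6-dien-1-yl]-3,4-dimethoxyphenyl}-7-methoxy-5-[(triisopropylsilyl)oxy]-2,3-dihydro-4H-chromen-4-one | COc1cc(O[Si](C(C)C)(C(C)C)C(C)C)c2c(c1)O[C@H](c1ccc(OC)c(OC)c1C/C=C(\C)CCC=C(C)C)CC2=O
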